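**Retrosynthetic overview**
- 16 ⇐ imidoyl chloride 15 (C1–CH3 by Negishi coupling) ⇐ lactam 14 ⇐ naphthol 13 (O-methylation).
- 13 ⇐ diarylmethane 8 + (E)-1-(phenylsulfinyl)propene 11. C1' of naphthalene ring C is bonded to C7 of the isoquinoline, to C2' and to C8a', so it is traced back to the CH2 of 8. Its anion forms C1'–C2' and C3'–C4' in one Michael–Dieckmann operation, and the hindered C7–C1' axis appears only on aromatisation.
- The three-carbon partner is a propyne equivalent. Sulfinyl is chosen instead of sulfonyl because sulfur can then leave C3' by thermal syn-elimination, which needs no acidic hydrogen at C2'.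
- 8 ⇐ Negishi coupling of bromolactam 4 with benzylzinc 7 (from toluate 5). 4 ⇐ enantioselective rhodium-catalysed C–H annulation of hydroxamate 3 (from acid 1) with propene, which sets C3.
- Ring order: rings A (isoquinoline benzo ring) and D (C5'–C8') come from 1 and 5; ring B (lactam) closes in step 2; ring C (C1'–C4', C4a', C8a') closes in step 6.

Key step: step 6

Assumption: the target structure fixes only C3 (R) and leaves the C7–C1' biaryl axis undefined, so the axis is not controlled and 13–16 are expected as mixtures of the two atropisomers, both covered by the structure as drawn.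

**Step 1**
Reactants: 1 3-bromo-2-methoxybenzoic acid
Product: 3 3-bromo-2-methoxy-N-(pivaloyloxy)benzamide, via 3-bromo-2-methoxybenzoyl chloride 2 (not isolated)
Conditions: (COCl)2, DMF (cat.), CH2Cl2, 23 °C; concentrate; then PivONH3+ CF3SO3−, K2CO3, EtOAc/H2O, 0 → 23 °C
Reagents that add atoms: O-pivaloylhydroxylamine (used as its triflate salt), CC(C)(C)C(=O)ON
Why: Acyl chloride formation followed by Schotten–Baumann acylation of the hydroxylamine nitrogen gives the O-acyl hydroxamate, whose N–O bond is the directing group and internal oxidant of step 2; the aryl bromide and the ether are inert to both operations.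

**Step 2**
Reactants: 3 3-bromo-2-methoxy-N-(pivaloyloxy)benzamide
Product: 4 (R)-7-bromo-8-methoxy-3-methyl-3,4-dihydroisoquinolin-1(2H)-one
Conditions: Cp^xRh(C2H4)2 (5 mol%; Cp^x = enantiopure binaphthyl-fused cyclopentadienyl with 3,3'-OMe groups), (PhCO2)2 (5 mol%), propene (2 bar), EtOH, 23 °C
Reagents that add atoms: propene, CC=C
Why: Enantioselective rhodium-catalysed C–H annulation of an O-acyl benzhydroxamate with a terminal alkene: trivalent rhodium (from the monovalent precatalyst and the peroxide) metallates C6, the only free ortho position, propene inserts with the aryl group going to CH2, and C–N bond formation with N–O cleavage closes ring B, the chiral Cp^x ligand choosing the propene face so that the ligand antipode leading to 3R is used.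

**Step 3**
Reactants: 5 methyl 2-methoxy-6-methylbenzoate
Product: 6 methyl 2-(bromomethyl)-6-methoxybenzoate
Conditions: NBS, AIBN (cat.), PhCF3, 85 °C
Reagents that add atoms: N-bromosuccinimide, O=C1CCC(=O)N1Br
Why: Wohl–Ziegler radical bromination at the only benzylic C–H bonds; the ester-deactivated ring and the non-polar radical conditions disfavour nuclear bromination.

**Step 4**
Reactants: 6 methyl 2-(bromomethyl)-6-methoxybenzoate; 4 (R)-7-bromo-8-methoxy-3-methyl-3,4-dihydroisoquinolin-1(2H)-one
Product: 8 methyl 2-methoxy-6-{[(R)-8-methoxy-3-methyl-1-oxo-1,2,3,4-tetrahydroisoquinolin-7-yl]methyl}benzoate, via benzylzinc bromide 7 (not isolated)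
Conditions: 6, Zn, LiCl, THF, 23 °C; then 4, Pd(OAc)2 (2 mol%), SPhos (4 mol%), THF, 23 → 50 °C
Reagents that add atoms: none
Why: Zinc inserts into the benzylic C–Br bond without touching the ester, and Negishi sp3–sp2 coupling under Pd/SPhos joins the benzyl group to C7 of 4; this catalyst system tolerates the ortho-methoxy group and the lactam N–H, and no stereocentre is involved.

**Step 5**
Reactants: 9 methyl phenyl sulfoxide
Product: 11 (E)-1-(phenylsulfinyl)propene, via diethyl [(phenylsulfinyl)methyl]phosphonate 10 (not isolated)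
Conditions: LiN(iPr)2 (2.1 equiv), THF, −78 °C; ClP(O)(OEt)2; then CH3CHO, −78 → 23 °C
Reagents that add atoms: acetaldehyde, CC=O
Why: C-phosphorylation of the sulfinyl carbanion gives the phosphonate anion in situ, and Horner–Wadsworth–Emmons olefination of acetaldehyde should give the vinyl sulfoxide mainly as the E isomer; either alkene isomer would serve, because C2' and C3' both end up sp2.

**Step 6**
Reactants: 8 methyl 2-methoxy-6-{[(R)-8-methoxy-3-methyl-1-oxo-1,2,3,4-tetrahydroisoquinolin-7-yl]methyl}benzoate; 11 (E)-1-(phenylsulfinyl)propene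
Product: 13 (R)-7-(4-hydroxy-5-methoxy-2-methylnaphthalen-1-yl)-8-methoxy-3-methyl-3,4-dihydroisoquinolin-1(2H)-one, via β-keto sulfoxide 12 (not isolated)
Conditions: LiN(iPr)2 (2.1 equiv), THF, −78 °C; 11, −78 → 0 °C; AcOH; then toluene, 90 °C
Reagents that add atoms: none
Why: Proposed new method: two equivalents of LiN(iPr)2 remove first the lactam N–H and then a proton of the doubly benzylic CH2, which is acidified by the ortho ester; this carbanion adds to the methyl-bearing β-carbon of 11 (C1'–C2'), the α-sulfinyl carbanion so formed acylates the neighbouring ester in a 6-exo-trig Dieckmann closure (C3'–C4', ring C), and after neutralisation the β-keto sulfoxide 12 loses PhSOH by thermal syn-elimination across C3'–C2' and the resulting dienone tautomerises to the naphthol. The closest known reactions are the Staunton–Weinreb annulation of ortho-toluate anions with Michael acceptors, the acylation of sulfinyl carbanions by esters and the use of vinyl sulfoxides as alkyne equivalents; a diarylmethane donor has not been combined with a propenyl sulfoxide in this way. The sulfinyl group is preferred to a sulfonyl group because the hydrogen that must leave from C2' is not acidic, so that a β-keto sulfone would rest as its C3' enolate, whereas the sulfoxide eliminates intramolecularly and without base. No stereocentre is created, since C1', C2' and C3' all become sp2, C3 lies far from every anionic site, and the C7–C1' axis forms on aromatisation without control. Regiochemistry follows from polarity (the donor carbon attacks the β-carbon that carries the methyl group and the ester carbon becomes C4', peri to the 5'-methoxy group), and chemoselectivity rests on the higher acidity of the ester-flanked CH2 over C4–H2 of the lactam and on using no more than two equivalents of base.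

**Step 7**
Reactants: 13 (R)-7-(4-hydroxy-5-methoxy-2-methylnaphthalen-1-yl)-8-methoxy-3-methyl-3,4-dihydroisoquinolin-1(2H)-one
Product: 14 (R)-7-(4,5-dimethoxy-2-methylnaphthalen-1-yl)-8-methoxy-3-methyl-3,4-dihydroisoquinolin-1(2H)-one
Conditions: MeI, K2CO3, DMF, 40 °C
Reagents that add atoms: iodomethane, CI
Why: Williamson O-methylation of the naphthol, whose phenoxide forms with K2CO3 while the much less acidic lactam N–H stays untouched.

**Step 8**
Reactants: 14 (R)-7-(4,5-dimethoxy-2-methylnaphthalen-1-yl)-8-methoxy-3-methyl-3,4-dihydroisoquinolin-1(2H)-one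
Product: 15 (R)-1-chloro-7-(4,5-dimethoxy-2-methylnaphthalen-1-yl)-8-methoxy-3-methyl-3,4-dihydroisoquinoline
Conditions: POCl3, toluene, 90 °C; evaporate; cold aq. NaHCO3 wash; used crude
Reagents that add atoms: phosphoryl chloride, O=P(Cl)(Cl)Cl
Why: Vilsmeier-type activation of the secondary lactam through its O-phosphorylated iminium ion gives the cyclic imidoyl chloride; no formamide is present, so the electron-rich arenes are not formylated, and C3 cannot epimerise.

**Step 9**
Reactants: 15 (R)-1-chloro-7-(4,5-dimethoxy-2-methylnaphthalen-1-yl)-8-methoxy-3-methyl-3,4-dihydroisoquinoline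
Product: 16 (R)-7-(4,5-dimethoxy-2-methylnaphthalen-1-yl)-8-methoxy-1,3-dimethyl-3,4-dihydroisoquinoline
Conditions: MeZnCl, Pd(PPh3)4 (5 mol%), THF, 50 °C
Reagents that add atoms: methylzinc chloride, C[Zn]Cl
Why: Negishi cross-coupling of the imidoyl chloride, which adds oxidatively to zerovalent palladium like an acyl or vinyl chloride, installs the C1 methyl group and gives the cyclic ketimine without touching C3.

**Compound list**
1 | 3-bromo-2-methoxybenzoic acid | COc1c(Br)cccc1C(=O)O | starting material
2 | 3-bromo-2-methoxybenzoyl chloride (formed in situ) | COc1c(Br)cccc1C(=O)Cl | intermediate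
3 | 3-bromo-2-methoxy-N-(pivaloyloxy)benzamide | COc1c(Br)cccc1C(=O)NOC(=O)C(C)(C)C | intermediate
4 | (R)-7-bromo-8-methoxy-3-methyl-3,4-dihydroisoquinolin-1(2H)-one | COc1c(Br)ccc2c1C(=O)N[C@H](C)C2 | intermediate
5 | methyl 2-methoxy-6-methylbenzoate | COC(=O)c1c(C)cccc1OC | starting material
6 | methyl 2-(bromomethyl)-6-methoxybenzoate | COC(=O)c1c(CBr)cccc1OC | intermediate
7 | [3-methoxy-2-(methoxycarbonyl)benzyl]zinc bromide (formed in situ) | COC(=O)c1c(C[Zn]Br)cccc1OC | intermediate
8 | methyl 2-methoxy-6-{[(R)-8-methoxy-3-methyl-1-oxo-1,2,3,4-tetrahydroisoquinolin-7-yl]methyl}benzoate | COC(=O)c1c(OC)cccc1Cc1ccc2c(c1OC)C(=O)N[C@H](C)C2 | intermediate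
9 | methyl phenyl sulfoxide (racemic) | CS(=O)c1ccccc1 | starting material
10 | diethyl [(phenylsulfinyl)methyl]phosphonate (formed in situ) | CCOP(=O)(CS(=O)c1ccccc1)OCC | intermediate
11 | (E)-1-(phenylsulfinyl)propene (racemic at sulfur) | C/C=C/S(=O)c1ccccc1 | intermediate
12 | (3R)-8-methoxy-7-[5-methoxy-2-methyl-4-oxo-3-(phenylsulfinyl)-1,2,3,4-tetrahydronaphthalen-1-yl]-3-methyl-3,4-dihydroisoquinolin-1(2H)-one (diastereomer mixture, formed in situ) | COc1cccc2c1C(=O)C(S(=O)c1ccccc1)C(C)C2c1ccc2c(c1OC)C(=O)N[C@H](C)C2 | intermediate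
13 | (R)-7-(4-hydroxy-5-methoxy-2-methylnaphthalen-1-yl)-8-methoxy-3-methyl-3,4-dihydroisoquinolin-1(2H)-one | COc1cccc2c1c(O)cc(C)c2-c1ccc2c(c1OC)C(=O)N[C@H](C)C2 | intermediate
14 | (R)-7-(4,5-dimethoxy-2-methylnaphthalen-1-yl)-8-methoxy-3-methyl-3,4-dihydroisoquinolin-1(2H)-one | COc1cccc2c1c(OC)cc(C)c2-c1ccc2c(c1OC)C(=O)N[C@H](C)C2 | intermediate
15 | (R)-1-chloro-7-(4,5-dimethoxy-2-methylnaphthalen-1-yl)-8-methoxy-3-methyl-3,4-dihydroisoquinoline | COc1cccc2c1c(OC)cc(C)c2-c1ccc2c(c1OC)C(Cl)=N[C@H](C)C2 | intermediate
16 | (R)-7-(4,5-dimethoxy-2-methylnaphthalen-1-yl)-8-methoxy-1,3-dimethyl-3,4-dihydroisoquinoline | COc1c(-c2c(C)cc(OC)c3c(OC)cccc23)ccc2c1C(C)=N[C@H](C)C2 | target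

Total step count: 9. Longest linear sequence: 7 steps (steps 1, 2, 4, 6, 7, 8, 9).

**Steps most likely to fail**

1. Step 6. The hindered dianion may add too slowly to the β-methyl vinyl sulfoxide, so that proton transfer from the acceptor, intermolecular Claisen self-condensation or retro-Michael loss of the sulfinyl carbanion wins over ring closure. The fallback sets out from 8 and uses known chemistry. The same dianion (LiN(iPr)2, THF, −78 °C) is combined with tert-butyl (E)-but-2-enoate, the acceptor class for which the Staunton–Weinreb annulation is established. This should give tert-butyl 8-methoxy-4-[(3R)-8-methoxy-3-methyl-1-oxo-1,2,3,4-tetrahydroisoquinolin-7-yl]-3-methyl-1-oxo-1,2,3,4-tetrahydronaphthalene-2-carboxylate F1. CF3CO2H cleaves the tert-butyl ester and the β-keto acid decarboxylates on warming to (3R)-8-methoxy-7-(5-methoxy-2-methyl-4-oxo-1,2,3,4-tetrahydronaphthalen-1-yl)-3-methyl-3,4-dihydroisoquinolin-1(2H)-one F2. Aerobic dehydrogenation with divalent palladium (Pd(O2CCF3)2, 2-(dimethylamino)pyridine, TsOH, O2, DMSO, 80 °C) aromatises ring C, and the route is rejoined at 13.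

2. Step 2. Propene is small and unbiased, so control of insertion regiochemistry and of its enantiotopic faces by the chiral ligand may be incomplete. The fallback sets out from 1 and takes C3 from the chiral pool. Carboxylate-directed ortho-iodination (Pd(OAc)2 cat., PhI(OAc)2, I2, DMF) at the only free ortho position should give 3-bromo-6-iodo-2-methoxybenzoic acid F3. MeI/K2CO3 gives methyl 3-bromo-6-iodo-2-methoxybenzoate F4. Zinc insertion (Zn, DMF) into commercial, D-alaninol-derived tert-butyl N-[(2R)-1-iodopropan-2-yl]carbamate gives (R)-[2-(tert-butoxycarbonylamino)propyl]zinc iodide F5. Negishi coupling of F5 at the C–I bond of F4 (Pd2(dba)3, SPhos, 23 °C, C–Br untouched) gives methyl 3-bromo-6-[(2R)-2-(tert-butoxycarbonylamino)propyl]-2-methoxybenzoate F6. CF3CO2H followed by K2CO3 in MeOH at 60 °C removes the carbamate and closes the lactam, and the route is rejoined at 4.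

3. Step 9. The moisture-sensitive imidoyl chloride may hydrolyse back to the lactam, and oxidative addition at C1, shielded by the peri 8-methoxy group, may be slow. The fallback sets out from 14 and replaces cross-coupling by carbonyl addition. Boc2O/DMAP gives tert-butyl (3R)-7-(4,5-dimethoxy-2-methylnaphthalen-1-yl)-8-methoxy-3-methyl-1-oxo-3,4-dihydroisoquinoline-2(1H)-carboxylate F7. MeLi (THF, −78 °C) adds to the activated ring carbonyl with ring opening to tert-butyl N-[(2R)-1-[2-acetyl-4-(4,5-dimethoxy-2-methylnaphthalen-1-yl)-3-methoxyphenyl]propan-2-yl]carbamate F8. CF3CO2H, then NaHCO3, removes the carbamate and the amino ketone cyclodehydrates to the ketimine, so the route is rejoined at 16.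

**Further compounds**
F1 | step 6 | tert-butyl 8-methoxy-4-[(3R)-8-methoxy-3-methyl-1-oxo-1,2,3,4-tetrahydroisoquinolin-7-yl]-3-methyl-1-oxo-1,2,3,4-tetrahydronaphthalene-2-carboxylate | COc1cccc2c1C(=O)C(C(=O)OC(C)(C)C)C(C)C2c1ccc2c(c1OC)C(=O)N[C@H](C)C2
F2 | step 6 | (3R)-8-methoxy-7-(5-methoxy-2-methyl-4-oxo-1,2,3,4-tetrahydronaphthalen-1-yl)-3-methyl-3,4-dihydroisoquinolin-1(2H)-one | COc1cccc2c1C(=O)CC(C)C2c1ccc2c(c1OC)C(=O)N[C@H](C)C2
F3 | step 2 | 3-bromo-6-iodo-2-methoxybenzoic acid | COc1c(Br)ccc(I)c1C(=O)O
F4 | step 2 | methyl 3-bromo-6-iodo-2-methoxybenzoate | COC(=O)c1c(I)ccc(Br)c1OC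
F5 | step 2 | (R)-[2-(tert-butoxycarbonylamino)propyl]zinc iodide | CC(C)(C)OC(=O)N[C@H](C)C[Zn]I
F6 | step 2 | methyl 3-bromo-6-[(2R)-2-(tert-butoxycarbonylamino)propyl]-2-methoxybenzoate | COC(=O)c1c(C[C@@H](C)NC(=O)OC(C)(C)C)ccc(Br)c1OC
F7 | step 9 | tert-butyl (3R)-7-(4,5-dimethoxy-2-methylnaphthalen-1-yl)-8-methoxy-3-methyl-1-oxo-3,4-dihydroisoquinoline-2(1H)-carboxylate | COc1cccc2c1c(OC)cc(C)c2-c1ccc2c(c1OC)C(=O)N(C(=O)OC(C)(C)C)[C@H](C)C2
F8 | step 9 | tert-butyl N-[(2R)-1-[2-acetyl-4-(4,5-dimethoxy-2-methylnaphthalen-1-yl)-3-methoxyphenyl]propan-2-yl]carbamate | COc1cccc2c1c(OC)cc(C)c2-c1ccc(C[C@@H](C)NC(=O)OC(C)(C)C)c(C(C)=O)c1OC
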